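**Plan**
- Labels: ring B is the bromohydrin ring (B1 = CH carrying Ca, B2 and B3 = CH2, B4 = C(CH3)OH, B5 = CHBr, B6 = CH2). Ca is the carbon bearing the exocyclic =CH2 and Cb is its CH2 neighbour. In the epoxide ring (ring A), Cx carries Cb, Cy carries the isopropenyl group, Cz is the epoxide CH and Cw the epoxide C(CH3).
- Retrosynthesis, in order of cutting: the two epoxide C–O bonds of ring A; Cb–Cx (allylation of the (S)-carvone enolate); Ca=CH2 and Ca–Cb (both grown from a lactone carbonyl); B5–Br (SN2 with inversion); B4–O of a bridging δ-lactone (key); last the Diels–Alder bonds B1–B6 and B2–B3.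
- Forward: ring B arises by a catalytic asymmetric Diels–Alder reaction. The lactone ring follows by epoxide-opening lactonisation to a 2-oxabicyclo[2.2.2]octan-3-one, and bromide is set by inversion on that bicycle. The lactone is then opened to a 2-substituted allyl bromide. Ring A comes intact from carvone and is joined at Cx, the enone is transposed, and the epoxide is closed last.
- Enabling feature: on ring B the groups at B1 (Ca), B4 (OH) and B5 (Br) lie on one face (B1/B4 1,4-cis, B4/B5 1,2-cis). A carboxyl on B1 can therefore reach B4 across the ring and hold that oxygen in a lactone while B5 is inverted.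
- Stereochemistry: B1 comes from the Diels–Alder catalyst; B4 and B5 from a reagent-controlled epoxidation followed by two stereospecific inversions; Cy from (S)-carvone; Cx from alkylation trans to Cy; Cz and Cw from the Shi ketone.

Key step: step 4

Assumption: the triflimide-activated oxazaborolidine made from (S)-α,α-diphenylprolinol is taken to give the (R)-ester 3; should the sense of induction be the opposite one, the catalyst from (R)-α,α-diphenylprolinol is used and nothing else changes.

Step 1
Reactants: 1 isoprene; 2 2,2,2-trifluoroethyl acrylate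
Product: 3 2,2,2-trifluoroethyl (R)-4-methylcyclohex-3-ene-1-carboxylate
Conditions: (S)-3,3-diphenyl-1-(o-tolyl)tetrahydropyrrolo[1,2-c][1,3,2]oxazaborole (10 mol %), Tf2NH (8 mol %), CH2Cl2, −20 to 0 °C
Reagents that add atoms: none
Why: Lewis-acid-catalysed Diels–Alder reaction in which the cationic oxazaborolidine binds the acrylate and shields one of its faces, so that B1 is set by the catalyst, while the larger terminal orbital coefficient of isoprene leads to the 1,4-("para") adduct.

Step 2
Reactants: 3 2,2,2-trifluoroethyl (R)-4-methylcyclohex-3-ene-1-carboxylate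
Product: 4 (R)-4-methylcyclohex-3-ene-1-carboxylic acid
Conditions: LiOH·H2O, THF/H2O, 0 °C; then 1 M HCl
Reagents that add atoms: lithium hydroxide, [Li+].[OH-]
Why: Saponification of the activated trifluoroethyl ester is fast at 0 °C, so the α-centre B1 should not epimerise.

Step 3
Reactants: 4 (R)-4-methylcyclohex-3-ene-1-carboxylic acid
Product: 5 anti-epoxy acid (1S,3R,6R)-6-methyl-7-oxabicyclo[4.1.0]heptane-3-carboxylic acid
Conditions: Shi ketone of the L series (enantiomer of the D-fructose-derived ketone, made from L-sorbose; 30 mol %), Oxone (2KHSO5·KHSO4·K2SO4), K2CO3, Bu4NHSO4 (cat.), MeCN/(MeO)2CH2/aq. Na2B4O7 buffer, pH 10.5, 0 °C; then NaH2PO4 to pH 4 at 0 °C, extraction into CH2Cl2, used at once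
Reagents that add atoms: potassium peroxymonosulfate KHSO5 (oxidant of Oxone), [K+].[O-]S(=O)(=O)OO
Why: Shi epoxidation, in which the chiral dioxirane meets the trisubstituted alkene in a spiro transition state and, B1 being too remote to matter, the L-series ketone (mirror image of the ketone that converts 1-phenylcyclohexene into its (R,R)-oxide) should deliver oxygen to the face anti to the carboxylate, setting B4 and B5 under reagent control.

Step 4
Reactants: 5 anti-epoxy acid (1S,3R,6R)-6-methyl-7-oxabicyclo[4.1.0]heptane-3-carboxylic acid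
Product: 6 hydroxy lactone (1S,4R,6S)-6-hydroxy-1-methyl-2-oxabicyclo[2.2.2]octan-3-one
Conditions: (+)-camphorsulfonic acid (10 mol %), CH2Cl2, 0 °C to rt
Reagents that add atoms: none
Why: The protonated epoxide, with ring B flipped into a boat, holds the B1 carboxyl above B4, and the carbonyl oxygen attacks this tertiary, charge-bearing carbon on the side opposite the leaving epoxide oxygen (borderline SN2 opening with inversion at B4), the epoxide oxygen remaining on B5 as the hydroxyl. The closest known reaction type is the acid-catalysed Markovnikov epoxide-opening cyclisation of 4-substituted 1-methylcyclohexene oxides (α-terpineol epoxide to 2-hydroxy-1,8-cineole), the oxygen counterpart of Markovnikov halolactonisation. The one ring closed is the six-membered δ-lactone, formed in the 6-exo-tet mode when counted through B2–B3 (6-endo when counted through B6–B5), which completes the 2-oxabicyclo[2.2.2]octan-3-one. The new B4–O centre follows from the stereospecific backside opening and is therefore fixed by B1 (step 1) and the anti epoxide (step 3), while B5 keeps its oxygen anti to the lactone bridge. The step needs attack at B4 and not 5-exo attack at the secondary B5 (which would give a 6-oxabicyclo[3.2.1]octan-7-one); the methyl group on B4, which takes up the developing positive charge under Brønsted acid in a non-nucleophilic solvent, should secure this. Any syn epoxy acid cannot reach either carbon from the rear and should remain as a base-extractable acid.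

Step 5
Reactants: 6 hydroxy lactone (1S,4R,6S)-6-hydroxy-1-methyl-2-oxabicyclo[2.2.2]octan-3-one
Product: 8 bromo lactone (1S,4R,6R)-6-bromo-1-methyl-2-oxabicyclo[2.2.2]octan-3-one, via B5 triflate 7 (not isolated)
Conditions: Tf2O, 2,6-lutidine, CH2Cl2, −30 °C; then Bu4NBr, −30 to 40 °C
Reagents that add atoms: tetrabutylammonium bromide, CCCC[N+](CCCC)(CCCC)CCCC.[Br-]
Why: Sulfonylation followed by SN2 displacement, in which bromide should reach B5 from the side of the hydrogen-free lactone bridge with inversion (bromine syn to the B4 oxygen), while the lactone ties up the B4 oxygen so that no epoxide can form and the rigid bicycle offers no anti-periplanar hydrogen for β-elimination.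

Step 6
Reactants: 8 bromo lactone (1S,4R,6R)-6-bromo-1-methyl-2-oxabicyclo[2.2.2]octan-3-one
Product: 10 hydroxy allylsilane (1S,2R,4R)-2-bromo-1-methyl-4-[3-(trimethylsilyl)prop-1-en-2-yl]cyclohexan-1-ol, via bis(silylmethyl) carbinol 9 (not isolated)
Conditions: Me3SiCH2MgCl (excess), CeCl3 (anhydrous), THF, −78 °C to rt; aq. NH4Cl; then silica gel, CH2Cl2, rt
Reagents that add atoms: (trimethylsilylmethyl)magnesium chloride, C[Si](C)(C)C[Mg]Cl
Why: Cerium-promoted double addition of the weakly basic silylmethyl reagent to the lactone carbonyl followed by Peterson elimination of the β-hydroxysilane should give the 2-substituted allylsilane, opening the bicycle to the free B4 hydroxyl cis to bromine (a cis-bromohydrin alkoxide cannot close to an epoxide) without touching B1 or the secondary bromide.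

Step 7
Reactants: 10 hydroxy allylsilane (1S,2R,4R)-2-bromo-1-methyl-4-[3-(trimethylsilyl)prop-1-en-2-yl]cyclohexan-1-ol
Product: 11 trimethylsilyl ether of 10
Conditions: 1-(trimethylsilyl)imidazole, CH2Cl2, rt
Reagents that add atoms: 1-(trimethylsilyl)imidazole, C[Si](C)(C)n1ccnc1
Why: Acid-free silylation of the tertiary alcohol masks the only acidic proton ahead of the enolate alkylation and spares the acid-sensitive allylsilane.

Step 8
Reactants: 11 trimethylsilyl ether of 10
Product: 12 allylic bromide (1S,2R,4R)-2-bromo-4-(3-bromoprop-1-en-2-yl)-1-methylcyclohexyl trimethylsilyl ether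
Conditions: NBS, CH2Cl2, −78 to −40 °C, dark
Reagents that add atoms: N-bromosuccinimide, O=C1CCC(=O)N1Br
Why: Electrophilic bromodesilylation of an allylsilane, in which bromine adds to the alkene terminus and the β-silyl cation loses silicon, should give the allylic bromide, and because the allyl unit is symmetrical there is no regiochemical issue.

Step 9
Reactants: 12 allylic bromide (1S,2R,4R)-2-bromo-4-(3-bromoprop-1-en-2-yl)-1-methylcyclohexyl trimethylsilyl ether; 13 (S)-(+)-carvone
Product: 16 hydroxy enone (5S,6R)-6-{2-[(1R,3R,4S)-3-bromo-4-hydroxy-4-methylcyclohexyl]prop-2-en-1-yl}-2-methyl-5-(prop-1-en-2-yl)cyclohex-2-en-1-one, via lithium dienolate 14 (not isolated), via silyl ether enone 15 (not isolated)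
Conditions: 13, LiN(iPr)2 (1.0 equiv), THF, −78 °C; then 12, DMPU, −78 to −20 °C; then 10% aq. citric acid, THF/MeOH, 0 °C to rt
Reagents that add atoms: none
Why: Kinetic enolate alkylation, in which LiN(iPr)2 removes an α′ proton of carvone (from the CH2 between the carbonyl and Cy) to give the cross-conjugated dienolate and the allylic bromide should add on the face anti to the neighbouring isopropenyl group (Cx trans to Cy, also the more stable diequatorial isomer), the hindered secondary bromide being spared and the mild acid removing the silyl ether without protonating the alkenes.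

Step 10
Reactants: 16 hydroxy enone (5S,6R)-6-{2-[(1R,3R,4S)-3-bromo-4-hydroxy-4-methylcyclohexyl]prop-2-en-1-yl}-2-methyl-5-(prop-1-en-2-yl)cyclohex-2-en-1-one
Product: 17 tosylhydrazone of 16
Conditions: TsNHNH2, PPTS (cat.), EtOH, 50 °C
Reagents that add atoms: p-toluenesulfonyl hydrazide, Cc1ccc(cc1)S(=O)(=O)NN
Why: Condensation of the only carbonyl group with the sulfonyl hydrazide gives the α,β-unsaturated tosylhydrazone under mild acid that the alkenes, the bromide and the tertiary alcohol should tolerate.

Step 11
Reactants: 17 tosylhydrazone of 16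
Product: 20 triene alcohol (1S,2R,4R)-2-bromo-1-methyl-4-{3-[(1S,6S)-3-methyl-6-(prop-1-en-2-yl)cyclohex-2-en-1-yl]prop-1-en-2-yl}cyclohexan-1-ol, via allylic tosylhydrazine 18 (not isolated), via allylic diazene 19 (not isolated)
Conditions: catecholborane (excess), CHCl3, 0 °C; then NaOAc·3H2O, reflux
Reagents that add atoms: none
Why: Reductive 1,3-transposition of an enone tosylhydrazone, in which 1,2-hydride addition to C=N, loss of sulfinate and retro-ene extrusion of N2 from the allylic diazene deliver hydrogen to the ring CH beside Cw (making it CH2) and move the alkene to Cz=Cw without touching Cx or Cy.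

Step 12
Reactants: 20 triene alcohol (1S,2R,4R)-2-bromo-1-methyl-4-{3-[(1S,6S)-3-methyl-6-(prop-1-en-2-yl)cyclohex-2-en-1-yl]prop-1-en-2-yl}cyclohexan-1-ol
Product: 21 CNP0213097.1 (target)
Conditions: D-fructose-derived Shi ketone (30 mol %), Oxone (2KHSO5·KHSO4·K2SO4), K2CO3, Bu4NHSO4 (cat.), MeCN/(MeO)2CH2/aq. Na2B4O7 buffer, pH 10.5, 0 °C
Reagents that add atoms: potassium peroxymonosulfate KHSO5 (oxidant of Oxone), [K+].[O-]S(=O)(=O)OO
Why: Shi epoxidation, in which the electrophilic dioxirane should choose the trisubstituted Cz=Cw alkene over the two 1,1-disubstituted ones and, through the spiro transition state that gives (R,R)-1-phenylcyclohexene oxide, place oxygen on the face syn to the Cb chain on Cx and anti to the isopropenyl group, setting Cz and Cw.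

**Compound list**
1 | isoprene (2-methylbuta-1,3-diene) | CC(=C)C=C | starting material
2 | 2,2,2-trifluoroethyl acrylate | C=CC(=O)OCC(F)(F)F | starting material
3 | 2,2,2-trifluoroethyl (R)-4-methylcyclohex-3-ene-1-carboxylate | FC(F)(F)COC(=O)[C@@H]1CCC(C)=CC1 | intermediate
4 | (R)-4-methylcyclohex-3-ene-1-carboxylic acid | OC(=O)[C@@H]1CCC(C)=CC1 | intermediate
5 | (1S,3R,6R)-6-methyl-7-oxabicyclo[4.1.0]heptane-3-carboxylic acid (epoxide anti to the carboxyl) | OC(=O)[C@@H]1CC[C@@]2(C)O[C@H]2C1 | intermediate
6 | (1S,4R,6S)-6-hydroxy-1-methyl-2-oxabicyclo[2.2.2]octan-3-one (hydroxyl anti to the lactone oxygen) | O=C1O[C@@]2(C)CC[C@@H]1C[C@@H]2O | intermediate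
7 | (1S,4R,6S)-1-methyl-3-oxo-2-oxabicyclo[2.2.2]octan-6-yl trifluoromethanesulfonate | O=C1O[C@@]2(C)CC[C@@H]1C[C@@H]2OS(=O)(=O)C(F)(F)F | intermediate
8 | (1S,4R,6R)-6-bromo-1-methyl-2-oxabicyclo[2.2.2]octan-3-one (bromine syn to the lactone oxygen) | O=C1O[C@@]2(C)CC[C@@H]1C[C@H]2Br | intermediate
9 | (1S,2R,4R)-2-bromo-4-[2-hydroxy-1,3-bis(trimethylsilyl)propan-2-yl]-1-methylcyclohexan-1-ol | C[Si](C)(C)CC(O)(C[Si](C)(C)C)[C@@H]1CC[C@](C)(O)[C@H](Br)C1 | intermediate
10 | (1S,2R,4R)-2-bromo-1-methyl-4-[3-(trimethylsilyl)prop-1-en-2-yl]cyclohexan-1-ol | C=C(C[Si](C)(C)C)[C@@H]1CC[C@](C)(O)[C@H](Br)C1 | intermediate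
11 | trimethylsilyl ether of 10 | C=C(C[Si](C)(C)C)[C@@H]1CC[C@](C)(O[Si](C)(C)C)[C@H](Br)C1 | intermediate
12 | (1S,2R,4R)-2-bromo-4-(3-bromoprop-1-en-2-yl)-1-methylcyclohexyl trimethylsilyl ether | C=C(CBr)[C@@H]1CC[C@](C)(O[Si](C)(C)C)[C@H](Br)C1 | intermediate
13 | (S)-(+)-carvone | CC1=CC[C@@H](CC1=O)C(C)=C | starting material
14 | lithium dienolate of carvone (O–Li on the former carbonyl carbon, new C=C toward the α′ carbon) | CC1=CC[C@H](C(C)=C)C=C1O[Li] | intermediate
15 | trimethylsilyl ether of 16 | C=C(C[C@@H]1[C@@H](C(=C)C)CC=C(C)C1=O)[C@@H]1CC[C@](C)(O[Si](C)(C)C)[C@H](Br)C1 | intermediate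
16 | (5S,6R)-6-{2-[(1R,3R,4S)-3-bromo-4-hydroxy-4-methylcyclohexyl]prop-2-en-1-yl}-2-methyl-5-(prop-1-en-2-yl)cyclohex-2-en-1-one | C=C(C[C@@H]1[C@@H](C(=C)C)CC=C(C)C1=O)[C@@H]1CC[C@](C)(O)[C@H](Br)C1 | intermediate
17 | p-toluenesulfonylhydrazone of 16 | C=C(C[C@@H]1[C@@H](C(=C)C)CC=C(C)C1=NNS(=O)(=O)c1ccc(C)cc1)[C@@H]1CC[C@](C)(O)[C@H](Br)C1 | intermediate
18 | allylic tosylhydrazine from hydride addition to 17 (boron-bound in the flask, new N-bearing centre undefined) | C=C(C[C@@H]1[C@@H](C(=C)C)CC=C(C)C1NNS(=O)(=O)c1ccc(C)cc1)[C@@H]1CC[C@](C)(O)[C@H](Br)C1 | intermediate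
19 | allylic diazene from 18 | C=C(C[C@@H]1[C@@H](C(=C)C)CC=C(C)C1N=N)[C@@H]1CC[C@](C)(O)[C@H](Br)C1 | intermediate
20 | (1S,2R,4R)-2-bromo-1-methyl-4-{3-[(1S,6S)-3-methyl-6-(prop-1-en-2-yl)cyclohex-2-en-1-yl]prop-1-en-2-yl}cyclohexan-1-ol (ring A substituents trans) | C=C(C[C@@H]1[C@@H](C(=C)C)CCC(C)=C1)[C@@H]1CC[C@](C)(O)[C@H](Br)C1 | intermediate
21 | CNP0213097.1, (1S,2R,4R)-2-bromo-1-methyl-4-{3-[(1R,2R,3S,6S)-6-methyl-3-(prop-1-en-2-yl)-7-oxabicyclo[4.1.0]heptan-2-yl]prop-1-en-2-yl}cyclohexan-1-ol | C=C(C[C@@H]1[C@@H](C(=C)C)CC[C@]2(C)O[C@H]12)[C@@H]1CC[C@](C)(O)[C@H](Br)C1 | target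

**Step count and risks**
Total step count: 12. Longest linear sequence: 12 steps (from 1 and 2 to 21); carvone 13 enters at step 9.

Steps most likely to fail:

Step 4. The closure may take the wrong regiochemical course: 5-exo attack of the carboxyl on the secondary B5 from the chair with an axial carboxyl, or premature lactonisation of the carboxylate during step 3. The fallback sets out from 5 and returns at 6. The epoxide is opened by water instead of by its own carboxyl (HClO4 cat., THF/H2O, 0 °C). In the ground-state chair the Markovnikov preference and the trans-diaxial rule both direct water to B4, which should give (1R,3S,4S)-3,4-dihydroxy-4-methylcyclohexane-1-carboxylic acid F1. Only its tertiary B4 hydroxyl shares a face with the carboxyl, so azeotropic lactonisation (TsOH cat., toluene, reflux) can form only the δ-lactone 6.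

Step 5. Displacement at B5 may be slow, because the bromide must pass close to the lactone oxygen beside a fully substituted carbon. Alternatively the triflate may ionise with participation of the lactone oxygen, leading to retention or a shift of the acyloxy bridge. The fallback sets out from 6 and returns at 8. The sulfonate is given up in favour of an Appel-type redox bromination with tri-n-octylphosphine and CBr4 (toluene, 70 °C). The alkoxyphosphonium ion is displaced by bromide with inversion inside the ion pair under neutral, non-ionising conditions, and the strong P=O bond supplies the driving force that a slow sulfonate displacement lacks. It makes no compound beyond those of the list (F0).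

Step 12. Facial selectivity may be poor if the weak substrate bias opposes the reagent, and some oxidation of the 1,1-disubstituted alkenes is possible. The fallback sets out from 20 and returns at 21. Epoxidation without reagent control (mCPBA, NaHCO3, CH2Cl2, 0 °C) should give 21 together with the epoxide diastereomer F2, whose oxygen is anti to the Cb chain on Cx. Warming the mixture with pyrrolidine in water should open only that isomer, trans-diaxially at the secondary Cz, to the pyrrolidine amino alcohol F3. The same rule would force the amine onto the tertiary Cw of 21, so 21 should survive and be separated from the basic amino alcohol by chromatography.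

Further compounds
F1 | step 4 | (1R,3S,4S)-3,4-dihydroxy-4-methylcyclohexane-1-carboxylic acid | OC(=O)[C@@H]1CC[C@](C)(O)[C@@H](O)C1
F0 | step 5 | none | none
F2 | step 12 | ring A epoxide diastereomer of 21 (epoxide oxygen anti to the Cb chain on Cx) | C=C(C[C@@H]1[C@@H](C(=C)C)CC[C@@]2(C)O[C@@H]12)[C@@H]1CC[C@](C)(O)[C@H](Br)C1
F3 | step 12 | amino alcohol from F2 (pyrrolidin-1-yl on Cz syn to the Cb chain, hydroxyl on Cw anti to it) | C=C(C[C@@H]1[C@@H](C(=C)C)CC[C@@](C)(O)[C@@H]1N1CCCC1)[C@@H]1CC[C@](C)(O)[C@H](Br)C1
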